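**Plan**

Cuts: the C8–O tiglate and the two acetates go first; ring D is opened at C11–C13 (Stille), then at C7–C11 and O–C12 (an oxalate unit); ring C at C6–C7 (aldol); the chain at C8–C9 and C10–C14 in one operation; C9 at C9=C10 (methylenation); the cyclobutane at C1–C10 and C5–C6 (ketene [2+2]); what remains is a ring A cyclopentene from (R)-linalool.
Numbering and enabling feature: C1/C5 are the cyclobutane CH carbons (next to acetoxy C2 and methylcarbinol C4), C6 carries the lactone oxygen, C7=C11 is the butenolide alkene (C12 carbonyl, C13 acetoxymethyl), C8 is the tigloyloxy carbon, C9 the ring C CH2, C10 the quaternary carbon with methyl C14. C10 of the cyclobutane lies next to C6 (a ketone until ring C is closed) and holds C14 on the convex and the C9–C8 chain on the concave face of the ring A/cyclobutane bicycle, so a C9=C10–C6=O methylene ketone can accept a C8 acyl anion at C9 and then a methyl group at C10.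
Forward order: ring A (ring-closing metathesis), cyclobutane (dichloroketene cycloaddition), C9 methylene, three-component coupling, ring C (aldol onto C6), ring D (oxalate Dieckmann closure), C13 (Stille), then acetates and tiglate.
Stereochemistry: C4 is taken from (R)-linalool; C2 from a CBS reduction; C1 and C5 from ketene addition anti to both silyloxy groups; C10 from convex-face methylation of the enolate; C6 from the endo tether in the aldol; C8 from convex-face hydride delivery followed by Mitsunobu inversion.

Key step: step 9

Terms: exo = on the convex face of a cis-fused ring pair (for ring A and the cyclobutane the side of H1 and H5; for ring C the side of C14 and the lactone oxygen); endo = on the concave face. In the bicyclo[3.2.0]heptanones positions 1–6 are C1–C6 and position 7 is C10.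
Assumption: commercial (R)-(−)-linalool is taken as enantiomerically pure; its stereocentre becomes C4 and is not touched again.

**Route**

Step 1
Reactants: 1 (R)-linalool
Product: 2 (R)-1-methylcyclopent-2-en-1-ol
Conditions: second-generation Grubbs catalyst RuCl2(=CHPh)(PCy3)(H2IMes) (1 mol %), CH2Cl2, 40 °C
Reagents that add atoms: none
Why: Ring-closing olefin metathesis joins the vinyl carbon to the inner carbon of the trisubstituted alkene with loss of 2-methylpropene, a closure that the free tertiary allylic hydroxyl is known to favour, and the carbinol centre (the future C4) is not touched.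

Step 2
Reactants: 2 (R)-1-methylcyclopent-2-en-1-ol
Product: 3 (R)-triethyl[(1-methylcyclopent-2-en-1-yl)oxy]silane
Conditions: Et3SiOTf, 2,6-lutidine, CH2Cl2, −78 to 0 °C
Reagents that add atoms: triethylsilyl trifluoromethanesulfonate, CC[Si](CC)(CC)OS(=O)(=O)C(F)(F)F
Why: Silylation of a hindered tertiary alcohol with a silyl triflate and a non-nucleophilic base is standard and gives an ether that should withstand the oxidant, zinc, amide bases and organolithium used later yet fall to fluoride at the end.

Step 3
Reactants: 3 (R)-triethyl[(1-methylcyclopent-2-en-1-yl)oxy]silane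
Product: 4 (R)-4-methyl-4-(triethylsilyloxy)cyclopent-2-en-1-one
Conditions: dirhodium tetrakis(caprolactamate) Rh2(C6H10NO)4 (1 mol %), t-BuOOH (70% in water), K2CO3, CH2Cl2, rt
Reagents that add atoms: tert-butyl hydroperoxide, CC(C)(C)OO
Why: Peroxide-based allylic C–H oxidation (hydrogen abstraction by the tert-butylperoxyl radical, peroxide capture, loss of tert-butanol) can only start at the single allylic CH2 (C2) because the other allylic carbon C4 is quaternary, and capture at the unhindered end of the allyl radical should place the carbonyl at C2 with the alkene kept at C1=C5.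

Step 4
Reactants: 4 (R)-4-methyl-4-(triethylsilyloxy)cyclopent-2-en-1-one
Product: 5 (1S,4R)-4-methyl-4-(triethylsilyloxy)cyclopent-2-en-1-ol
Conditions: (R)-2-methyl-CBS-oxazaborolidine (20 mol %), catecholborane, toluene, −78 °C; aq. NaOH work-up
Reagents that add atoms: none
Why: Corey–Bakshi–Shibata reduction gives 1,2-reduction of the enone, and the (R)-catalyst, which treats the alkenyl carbon as the large group, delivers hydride to the face anti to the silyloxy group that the substrate itself should prefer, so the new C2 carbinol is expected to be (S) and cis to the C4 oxygen.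

Step 5
Reactants: 5 (1S,4R)-4-methyl-4-(triethylsilyloxy)cyclopent-2-en-1-ol
Product: 6 cis-bis(silyl ether) of ring A
Conditions: t-BuMe2SiCl, imidazole, DMF, rt
Reagents that add atoms: tert-butyldimethylsilyl chloride, CC(C)(C)[Si](C)(C)Cl
Why: Imidazole-promoted silylation of a secondary allylic alcohol is routine and places the second bulky ether on the same face as the first, which is the element that will direct the cycloaddition.

Step 6
Reactants: 6 cis-bis(silyl ether) of ring A; 7 trichloroacetyl chloride
Product: 9 dichlorocyclobutanone, via dichloroketene 8 (not isolated)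
Conditions: Zn–Cu couple, Et2O–DME, rt, slow addition of 7
Reagents that add atoms: trichloroacetyl chloride (compound 7), ClC(=O)C(Cl)(Cl)Cl
Why: Thermal ketene–alkene [2+2] cycloaddition with dichloroketene made in the flask by zinc dechlorination should occur on the face anti to both silyloxy groups, which sets C1 and C5 with their hydrogens on the oxygen-bearing face (cis ring fusion), and because the attacked face shows only H at C2 but the methyl group at C4 the bulky CCl2 end should bond to C1 and the slim carbonyl carbon to C5.

Step 7
Reactants: 9 dichlorocyclobutanone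
Product: 10 cyclobutanone
Conditions: Zn dust, NH4Cl, MeOH, rt
Reagents that add atoms: none
Why: Zinc reduction of α,α-dichlorocyclobutanones (two electron-transfer and protonation cycles through zinc enolates) is the standard sequel to the dichloroketene cycloaddition and, run with NH4Cl in place of acetic acid, should spare the tertiary silyl ether, with no stereocentre involved.

Step 8
Reactants: 10 cyclobutanone; 11 N,N-dimethylmethyleneiminium iodide (Eschenmoser's salt); 12 iodomethane
Product: 16 C10-methylene cyclobutanone, via cyclobutanone lithium enolate 13 (not isolated), via Mannich base 14 (not isolated), via trimethylammonium iodide 15 (not isolated)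
Conditions: LiN(SiMe3)2, THF, −78 °C; 11, −78 to 0 °C; then MeI (12), CH2Cl2, rt; then aq. NaHCO3, rt; used at once
Reagents that add atoms: N,N-dimethylmethyleneiminium iodide (compound 11), C=[N+](C)C.[I-]
Why: Eschenmoser methylenation, in which deprotonation can only take place at the C10 methylene (an enolate toward C5 would put a double bond at the ring-fusion carbon of the four-membered ring), the enolate undergoes a Mannich reaction with the iminium salt, and N-methylation followed by base-induced elimination of trimethylamine (E1cB) gives the exocyclic C9=C10 enone.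

Step 9
Reactants: 16 C10-methylene cyclobutanone; 17 2-methyl-1,3-dithiane; 12 iodomethane
Product: 20 C10-quaternary dithiane cyclobutanone, via 2-lithio-2-methyl-1,3-dithiane 18 (not isolated), via C10 lithium enolate 19 (not isolated)
Conditions: 17, n-BuLi, THF, −30 °C; HMPA (2.5 equiv), −78 °C; 16 in THF, −78 °C; then MeI (12), −78 to −40 °C
Reagents that add atoms: 2-methyl-1,3-dithiane (compound 17), CC1SCCCS1; iodomethane (compound 12), CI
Why: Hexamethylphosphoramide turns lithiodithiane 18 into a solvent-separated ion pair whose soft carbanion adds to the unhindered exocyclic carbon C9 (Michael addition, C8–C9 bond) instead of the carbonyl carbon C6, and the cyclobutanone enolate 19, planar at C10, is trapped in the same flask by SN2 C-methylation with iodomethane (C10–C14 bond). The closest known reaction type is the conjugate addition of 2-lithio-1,3-dithianes to enones in THF–HMPA with alkylation of the enolate in situ, a three-component coupling. No ring is closed in this step. The only new stereocentre, C10, is fixed in the methylation: ring A and its endo C4 methyl group cover the concave face of the bicyclo[3.2.0] enolate, so iodomethane should arrive on the convex face, C14 ends exo and the dithianylmethyl chain is pushed endo, cis to the C1–C2 bond. The step needs 1,4- over 1,2-addition, which the separated soft anion and the freely accessible CH2 terminus should secure, and C-alkylation on the convex face, which the soft electrophile and the shape of the cis-fused bicycle should secure; since C10 becomes quaternary, neither a second alkylation nor epimerisation can follow.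

Step 10
Reactants: 20 C10-quaternary dithiane cyclobutanone; 12 iodomethane
Product: 21 C8 methyl ketone
Conditions: MeI (12), CaCO3, MeCN–H2O (9:1), 45 °C
Reagents that add atoms: water, O
Why: Alkylative dithioacetal hydrolysis (S-methylation to a sulfonium ion, attack of water at C8, loss of the thioether) unmasks the C8 ketone under buffered, non-oxidising conditions that should leave the cyclobutanone and both silyl ethers alone.

Step 11
Reactants: 21 C8 methyl ketone; 22 methyl chlorooxoacetate
Product: 24 tricyclic C6 methyl oxalate, via lithium aldolate 23 (not isolated)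
Conditions: LiN(SiMe3)2 (1.05 equiv), THF, −78 °C; then 22, −78 to −20 °C
Reagents that add atoms: methyl chlorooxoacetate (compound 22), COC(=O)C(=O)Cl
Why: Deprotonation of the unhindered methyl group C7 is followed at once by 5-exo-trig aldol addition to the strain-activated C6 carbonyl, which closes ring C in the only possible cis fashion so that C7 enters on the concave face (where the chain already sits) and the C6 oxygen ends exo, and the tertiary lithium alkoxide is then O-acylated by the acid chloride as in the usual preparation of tert-alkyl methyl oxalates, which also shuts off the retro-aldol path.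

Step 12
Reactants: 24 tricyclic C6 methyl oxalate
Product: 25 tetracyclic 3-hydroxybutenolide
Conditions: LiN(SiMe3)2 (2.2 equiv), THF, −78 to −20 °C; cold 1 M HCl work-up
Reagents that add atoms: none
Why: Dieckmann-type crossed Claisen condensation, in which the C7 enolate of the C8 ketone attacks the distal, highly electrophilic oxalate carbonyl in a 5-exo-trig acyl substitution that expels methoxide and closes ring D, and tautomerisation of the α-keto lactone to the acidic conjugated enol should make the closure irreversible and, through proton exchange, return any C9 enolate to the productive path, while no stereocentre is created.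

Step 13
Reactants: 25 tetracyclic 3-hydroxybutenolide
Product: 26 C11 enol triflate
Conditions: Tf2O, i-Pr2NEt, CH2Cl2, −78 °C
Reagents that add atoms: trifluoromethanesulfonic anhydride, O=S(=O)(OS(=O)(=O)C(F)(F)F)C(F)(F)F
Why: Enol triflate formation from an acidic enol with triflic anhydride and a hindered amine is standard, and sulfonylation is expected at the C11 oxygen because only that product keeps the conjugated butenolide.

Step 14
Reactants: 26 C11 enol triflate; 27 (tributylstannyl)methanol
Product: 28 C13 hydroxymethyl butenolide
Conditions: Pd(PPh3)4 (10 mol %), LiCl (3 equiv), 1,4-dioxane, 90 °C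
Reagents that add atoms: (tributylstannyl)methanol (compound 27), CCCC[Sn](CO)(CCCC)CCCC
Why: Stille cross-coupling (oxidative addition of the electron-poor alkenyl triflate to palladium, chloride-assisted transfer of the oxygen-activated CH2OH group from tin, reductive elimination) forms the C11–C13 bond, a hydroxymethylation that is well established for alkenyl triflates and should tolerate ketone, lactone and silyl ethers.

Step 15
Reactants: 28 C13 hydroxymethyl butenolide
Product: 29 keto triol
Conditions: HF·pyridine, pyridine–THF, 0 °C to rt
Reagents that add atoms: none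
Why: Fluoride-driven Si–O cleavage by buffered HF·pyridine removes the tertiary triethylsilyl and the secondary tert-butyldimethylsilyl ether in one operation without acid or base strong enough to harm the ene-dicarbonyl lactone.

Step 16
Reactants: 29 keto triol; 30 acetic anhydride
Product: 31 keto diacetate
Conditions: Ac2O (2.5 equiv), pyridine, DMAP (5 mol %), CH2Cl2, 0 °C
Reagents that add atoms: acetic anhydride (compound 30), CC(=O)OC(C)=O
Why: Nucleophile-catalysed acylation with acetic anhydride esterifies the primary C13 and the secondary C2 hydroxyl, while the tertiary C4 hydroxyl is too hindered to react at 0 °C, so both acetates of the target are installed together.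

Step 17
Reactants: 31 keto diacetate
Product: 32 C8 endo alcohol
Conditions: NaBH4, CeCl3·7H2O, MeOH, −78 °C
Reagents that add atoms: none
Why: Luche reduction directs hydride to the carbonyl carbon of the conjugated C8 ketone and leaves lactone, acetates and alkene alone, and because the concave face of ring C is closed off by the cyclobutane, ring A and the endo C4 methyl group the hydride should arrive from the convex face and give the endo (8-epi) alcohol.

Step 18
Reactants: 32 C8 endo alcohol; 33 tiglic acid
Product: 34 CNP0210373.1
Conditions: PPh3, DIAD, toluene, 0 °C to rt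
Reagents that add atoms: tiglic acid (compound 33), C/C=C(\C)C(O)=O
Why: Mitsunobu esterification activates the secondary allylic C8 hydroxyl as an oxyphosphonium ion that tiglate displaces in an SN2 step from the open convex face, which inverts C8 to the exo tigloyloxy configuration of the target, while the tertiary C4 hydroxyl cannot react and the (E)-alkene of the acid is not isomerised.

**Compound list**

1 | (R)-linalool, (3R)-3,7-dimethylocta-1,6-dien-3-ol | C=C[C@](C)(O)CCC=C(C)C | starting material
2 | (R)-1-methylcyclopent-2-en-1-ol | C1C[C@@](C)(O)C=C1 | intermediate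
3 | (R)-triethyl[(1-methylcyclopent-2-en-1-yl)oxy]silane | C1C[C@@](C)(O[Si](CC)(CC)CC)C=C1 | intermediate
4 | (R)-4-methyl-4-(triethylsilyloxy)cyclopent-2-en-1-one | O=C1C[C@@](C)(O[Si](CC)(CC)CC)C=C1 | intermediate
5 | (1S,4R)-4-methyl-4-(triethylsilyloxy)cyclopent-2-en-1-ol, the two oxygens cis | C1=C[C@@H](O)C[C@@]1(C)O[Si](CC)(CC)CC | intermediate
6 | tert-butyldimethyl{[(1S,4R)-4-methyl-4-(triethylsilyloxy)cyclopent-2-en-1-yl]oxy}silane, cis-bis(silyl ether) of ring A | C1=C[C@@H](O[Si](C)(C)C(C)(C)C)C[C@@]1(C)O[Si](CC)(CC)CC | intermediate
7 | trichloroacetyl chloride | ClC(=O)C(Cl)(Cl)Cl | starting material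
8 | dichloroketene (not isolated) | ClC(Cl)=C=O | intermediate
9 | cis-fused 7,7-dichloro-2-exo-(tert-butyldimethylsilyloxy)-4-endo-methyl-4-exo-(triethylsilyloxy)bicyclo[3.2.0]heptan-6-one (C6 ketone on C5, CCl2 = C10 on C1) | ClC1(Cl)[C@@H]2[C@@H](O[Si](C)(C)C(C)(C)C)C[C@@](C)(O[Si](CC)(CC)CC)[C@@H]2C1=O | intermediate
10 | cis-fused 2-exo-(tert-butyldimethylsilyloxy)-4-endo-methyl-4-exo-(triethylsilyloxy)bicyclo[3.2.0]heptan-6-one | C1[C@@H]2[C@@H](O[Si](C)(C)C(C)(C)C)C[C@@](C)(O[Si](CC)(CC)CC)[C@@H]2C1=O | intermediate
11 | N,N-dimethylmethyleneiminium iodide (Eschenmoser's salt) | C=[N+](C)C.[I-] | starting material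
12 | iodomethane | CI | starting material
13 | lithium enolate of 10, C10=C6–OLi (not isolated) | [Li]OC1=C[C@@H]2[C@@H](O[Si](C)(C)C(C)(C)C)C[C@@](C)(O[Si](CC)(CC)CC)[C@H]12 | intermediate
14 | 7-[(dimethylamino)methyl] derivative of 10, Mannich base, C10 configuration of no consequence (not isolated) | CN(C)CC1[C@@H]2[C@@H](O[Si](C)(C)C(C)(C)C)C[C@@](C)(O[Si](CC)(CC)CC)[C@@H]2C1=O | intermediate
15 | trimethylammonium iodide from 14 (not isolated) | C[N+](C)(C)CC1[C@@H]2[C@@H](O[Si](C)(C)C(C)(C)C)C[C@@](C)(O[Si](CC)(CC)CC)[C@@H]2C1=O.[I-] | intermediate
16 | 7-methylene derivative of 10, the C9=C10–C6=O enone on ring A | C=C1[C@@H]2[C@@H](O[Si](C)(C)C(C)(C)C)C[C@@](C)(O[Si](CC)(CC)CC)[C@@H]2C1=O | intermediate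
17 | 2-methyl-1,3-dithiane | CC1SCCCS1 | starting material
18 | 2-lithio-2-methyl-1,3-dithiane (not isolated) | [Li]C1(C)SCCCS1 | intermediate
19 | lithium enolate of the conjugate adduct, C10 bearing the (2-methyl-1,3-dithian-2-yl)methyl chain (not isolated) | [Li]OC1=C(CC2(C)SCCCS2)[C@@H]3[C@@H](O[Si](C)(C)C(C)(C)C)C[C@@](C)(O[Si](CC)(CC)CC)[C@H]13 | intermediate
20 | 7-exo-methyl-7-endo-[(2-methyl-1,3-dithian-2-yl)methyl] derivative of 10 (C10 quaternary, C14 exo, chain endo) | CC1(SCCCS1)C[C@]2(C)[C@@H]3[C@@H](O[Si](C)(C)C(C)(C)C)C[C@@](C)(O[Si](CC)(CC)CC)[C@@H]3C2=O | intermediate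
21 | 7-exo-methyl-7-endo-(2-oxopropyl) derivative of 10 (C8 methyl ketone, C6 cyclobutanone) | CC(=O)C[C@]1(C)[C@@H]2[C@@H](O[Si](C)(C)C(C)(C)C)C[C@@](C)(O[Si](CC)(CC)CC)[C@@H]2C1=O | intermediate
22 | methyl chlorooxoacetate | COC(=O)C(=O)Cl | starting material
23 | lithium C6 alkoxide of the tricyclic aldol: ring A, cyclobutane and ring C fused cis-syn-cis, C8 ketone, C6 oxygen exo (not isolated) | O=C1C[C@]2(C)[C@@H]3[C@@H](O[Si](C)(C)C(C)(C)C)C[C@@](C)(O[Si](CC)(CC)CC)[C@@H]3[C@]2(O[Li])C1 | intermediate
24 | tricyclic C8 ketone with exo C6–O–C(=O)–CO2Me (methyl oxalate), C14 exo, C2 exo OTBS, C4 exo OTES | O=C1C[C@]2(C)[C@@H]3[C@@H](O[Si](C)(C)C(C)(C)C)C[C@@](C)(O[Si](CC)(CC)CC)[C@@H]3[C@]2(OC(=O)C(=O)OC)C1 | intermediate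
25 | tetracyclic 3-hydroxybutenolide: lactone C6–O–C12(=O), C11–OH, C7=C11, C8 ketone, C2 exo OTBS, C4 exo OTES | O=C1C[C@]2(C)[C@@H]3[C@@H](O[Si](C)(C)C(C)(C)C)C[C@@](C)(O[Si](CC)(CC)CC)[C@@H]3[C@@]24OC(=O)C(O)=C14 | intermediate
26 | C11 trifluoromethanesulfonate of 25 | O=C1C[C@]2(C)[C@@H]3[C@@H](O[Si](C)(C)C(C)(C)C)C[C@@](C)(O[Si](CC)(CC)CC)[C@@H]3[C@@]24OC(=O)C(OS(=O)(=O)C(F)(F)F)=C14 | intermediate
27 | (tributylstannyl)methanol | CCCC[Sn](CO)(CCCC)CCCC | starting material
28 | tetracyclic butenolide with C11–CH2OH (C13), C8 ketone, C2 exo OTBS, C4 exo OTES | O=C1C[C@]2(C)[C@@H]3[C@@H](O[Si](C)(C)C(C)(C)C)C[C@@](C)(O[Si](CC)(CC)CC)[C@@H]3[C@@]24OC(=O)C(CO)=C14 | intermediate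
29 | C8 ketone with free C2 (exo), C4 (exo) and C13 hydroxyls | O=C1C[C@]2(C)[C@@H]3[C@@H](O)C[C@@](C)(O)[C@@H]3[C@@]24OC(=O)C(CO)=C14 | intermediate
30 | acetic anhydride | CC(=O)OC(C)=O | starting material
31 | C8 ketone, C2 and C13 acetates, C4 tertiary alcohol | O=C1C[C@]2(C)[C@@H]3[C@@H](OC(C)=O)C[C@@](C)(O)[C@@H]3[C@@]24OC(=O)C(COC(C)=O)=C14 | intermediate
32 | C8 endo alcohol (8-epi alcohol), C2 and C13 acetates, C4 tertiary alcohol | O[C@@H]1C[C@]2(C)[C@@H]3[C@@H](OC(C)=O)C[C@@](C)(O)[C@@H]3[C@@]24OC(=O)C(COC(C)=O)=C14 | intermediate
33 | tiglic acid, (E)-2-methylbut-2-enoic acid | C/C=C(\C)C(O)=O | starting material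
34 | CNP0210373.1: C8 exo tiglate, C2 exo acetate, C13 acetate, C4 exo tertiary alcohol with endo methyl, C14 exo, rings A and C syn on the cyclobutane | C/C=C(\C)C(=O)O[C@H]1C[C@]2(C)[C@@H]3[C@@H](OC(C)=O)C[C@@](C)(O)[C@@H]3[C@@]23OC(=O)C(COC(C)=O)=C13 | target

**Step count and risks**

Total steps: 18. Longest linear sequence: 18 steps from (R)-linalool (1); all other numbered starting materials are commercial and enter directly.

The three steps most likely to fail:

1. The three-component coupling (step 9). The lithiodithiane may attack the strained C6 carbonyl instead of C9, or enone 16 may oligomerise before it is intercepted; either drains material before the enolate can be methylated. The fallback builds the quaternary centre by two successive enolate alkylations that keep the decisive order (chain first, methyl last) but need no enone. It sets out from cyclobutanone 10: deprotonation with LiN(SiMe3)2 and alkylation with propargyl bromide would give the C10-propargyl cyclobutanone F1. A second deprotonation and methylation with iodomethane 12 on the convex face would give the C10-methyl C10-propargyl cyclobutanone F2 (methyl exo, propargyl endo). Markovnikov hydration of the terminal alkyne (Ph3PAuNTf2, aqueous dioxane) would then give methyl ketone 21, where the route is rejoined.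

2. The ring D closure (step 12). β-Elimination of the oxalate from the C7 enolate (E1cB toward a C6=C7 enone) or irreversible enolisation toward C9 may outrun the acyl transfer. The fallback reverses the order of bond formation so that no enolate has a leaving group in the β-position. It sets out from methyl ketone 21: crossed Claisen condensation with dimethyl oxalate under equilibrating conditions (NaOMe, MeOH–THF) would give the 2,4-dioxo ester F3 as its sodium enolate. Its doubly activated C7 would add reversibly to the C6 carbonyl and the aldolate would lactonise onto the ester, so that all equilibria drain to the salt of hydroxybutenolide 25, which is released on acidification and rejoins the route.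

3. The inversion at C8 (step 18). The concave C8 hydroxyl may be too shielded for the bulky phosphonium–azodicarboxylate adduct, so that activation is slow and elimination toward C9 or acetyl migration from C13 competes. The fallback separates activation from displacement. It sets out from alcohol 32: mesylation (MeSO2Cl, Et3N, CH2Cl2, −20 °C) would give the C8 endo mesylate F4, which carries a much smaller leaving group. Displacement with cesium tiglate (CsO2CC(CH3)=CHCH3, 18-crown-6, toluene) from the open convex face would invert C8 and give target 34 directly.

Further compounds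
F1 | step 9 | 7-(prop-2-yn-1-yl) derivative of cyclobutanone 10, C10 configuration of no consequence | C#CCC1[C@@H]2[C@@H](O[Si](C)(C)C(C)(C)C)C[C@@](C)(O[Si](CC)(CC)CC)[C@@H]2C1=O
F2 | step 9 | 7-exo-methyl-7-endo-(prop-2-yn-1-yl) derivative of cyclobutanone 10 | C#CC[C@]1(C)[C@@H]2[C@@H](O[Si](C)(C)C(C)(C)C)C[C@@](C)(O[Si](CC)(CC)CC)[C@@H]2C1=O
F3 | step 12 | methyl 2,4-dioxo-5-(cyclobutanonyl)pentanoate from 21 (C7 oxalylated, C6 ketone still free) | COC(=O)C(=O)CC(=O)C[C@]1(C)[C@@H]2[C@@H](O[Si](C)(C)C(C)(C)C)C[C@@](C)(O[Si](CC)(CC)CC)[C@@H]2C1=O
F4 | step 18 | C8 endo methanesulfonate of 32 | CS(=O)(=O)O[C@@H]1C[C@]2(C)[C@@H]3[C@@H](OC(C)=O)C[C@@](C)(O)[C@@H]3[C@@]24OC(=O)C(COC(C)=O)=C14
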